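## The problem

Arthonioic acid 27 is a depside in which the carboxyl group of ring A, a 2,4-dihydroxy-6-(2-oxoheptyl)benzoyl unit, is esterified with the C4 oxygen of ring B, a 2-methoxy-6-(2-oxoheptyl)benzoic acid. The molecule has no stereocenter and no fused ring, so the task is one of substitution pattern and functional-group compatibility. Each ring carries an oxygen at C2, the carboxyl carbon at C1 and a CH2 carbon at C6 on three neighbouring ring atoms, and on ring B the two oxygens must also be told apart (methyl ether at C2, acylated oxygen at C4) while the carboxyl group ends up free. Three features are fragile: the hindered aryl ester, which the enol or enolate of the ortho 2-oxoheptyl arm can attack to close an isocoumarin and expel ring B; the 2-(2-oxoalkyl)benzoic acid units, which collapse to isocoumarins when the carboxyl group is activated; and the free resorcylic acid patterns, which decarboxylate easily. The ring A ketone therefore has to be masked while the ester is made, and the last steps have to be neutral or mildly acidic. The feature that opens the key step is on ring B: carboxyl carbon C1 and CH2 carbon C6 sit on adjacent ring atoms and C1 is flanked by the C2 methoxy group, which is the pattern a 3-methoxyaryne leaves when it inserts into a C–C bond of a malonate.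

## Retrosynthesis

**Unmasking (27 from 26 from 25).** The last bonds cut are three O–benzyl bonds (two ethers on ring A, one ester on ring B) and, before that, the dioxolane on the ring A ketone. Hydrogenolysis is placed last because it is neutral and leaves only toluene. Base is excluded once ketone and aryl ester sit ortho on ring A. The forward steps must leave the depside ester and both ketones alone.

**Depside ester (25 to 24 + 18).** Cutting the aryl ester C–O bond splits the target into two benzoic acid halves of similar size. Building ring A on a preformed ester would be the alternative, but it puts an acyclic polyketone next to a good leaving group. The forward reaction must acylate the phenol of 18 with the di-ortho-substituted acid 24. The ketone of 24 is masked because an activated 2-(2-oxoalkyl)benzoic acid would close to an isocoumarin. The ring B carboxyl is carried as a benzyl ester so that one hydrogenolysis frees everything.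

**Protecting-group exchange on ring B (18 from 17 from 16).** The benzyl ether that carries the C4 oxygen through the aryne chemistry must leave before the benzyl ester is put on, since both are cleaved by hydrogen. Keto acid 16 is therefore debenzylated to 17, and the carboxylate of 17 is alkylated with bicarbonate as base, which leaves the phenol free.

**Side-chain ketone (16 to 13 + 14, 13 from 12 from 11).** The bond between the benzylic carbon and the ketone carbon is cut. In homophthalic anhydride 13 that benzylic carbon is doubly activated and can be acylated by hexanoyl chloride 14 under amine base. The extra carboxyl carbon then leaves as CO2 when the ring is opened. Anhydride 13 comes from diacid 12 and this from diester 11. This is simpler than adding a six-carbon nucleophile to a homophthalate ester, which would have to distinguish two esters.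

**Key disconnection (11 to 10 + 9).** Both carbon substituents of ring B are removed at once: the aryl–carboxyl bond at C1 and the aryl–CH2 bond at C6. What remains is aryne 10 and dimethyl malonate 9. Making the same two bonds one after the other would need two separate ortho-functionalizations on an electron-rich ring. The insertion makes them in one step, and the methoxy group of 10 decides which carbon receives which group. The aryne is released by fluoride from silylaryl triflate 8. The forward reaction needs regioselective addition and a ring closure of the aryl anion that is faster than its protonation.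

**Aryne precursor (8 from 7 from 3 from 1).** Either placement of silicon and triflate on the two aryne carbons releases the same aryne 10. The placement with triflate on the carbon next to OMe is chosen because it can be made without any regiochemical choice. Directed ortho-silylation of a 3,5-dialkoxyphenol derivative would have to choose between two flanked positions with little bias. In 5-bromovanillin 1 the bromine already marks the carbon for silicon, the neighbouring phenol becomes the triflate, and the aldehyde becomes the C4 oxygen by Dakin oxidation to hydroquinone 3. An O-to-C silyl shift onto the lithiated carbon then gives 7, and benzylation gives 8.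

**Ring A acid (24 from 23 from 22, 22 to 20 + 21).** The same benzylic carbon–ketone carbon bond is cut, here by lateral lithiation of toluate 20 and acylation with Weinreb amide 21, made from 14. Toluate 20 is the dibenzyl ether of commercial methyl orsellinate 19. Both ring A oxygens carry the same group and the ring carbon pattern can be bought, so one C–C bond formation suffices. Ketalization to 23 and saponification give 24. The same toluate chemistry could in principle serve ring B. The aryne insertion is kept there because it installs both carbon substituents in one step and delivers the side-chain carbon at the carboxyl level, where acylation needs only amine base.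

## Roads not taken

Alternative 1: Diels–Alder benzannulation of ring B. The cut goes through the C1–C2 and C5–C6 bonds of ring B. In the forward step the ketene-acetal diene 1,1-dimethoxy-3-(trimethylsilyloxy)buta-1,3-diene A1 would add thermally to benzyl 4-(2-pentyl-1,3-dioxolan-2-yl)but-2-ynoate A2. Loss of one alkoxy group and of the silyl group would give benzyl 4-hydroxy-2-methoxy-6-[(2-pentyl-1,3-dioxolan-2-yl)methyl]benzoate A3. The merits are real: the polarity of A1 fixes OMe next to the ester and the free hydroxyl para to it, and A3 is the dioxolane analogue of 18 and would arrive in one step, with no protecting-group exchange on ring B. The weak points lie in the partners. A2 has an alkyl group on the alkyne terminus and is a sluggish dienophile, so heating is needed that the moisture- and heat-sensitive A1 tolerates poorly. A2 itself needs several steps, and its skipped alkyne–ketal array is prone to propargyl–allenyl isomerization under base. Ring A is not addressed. In comparison, if the cycloaddition works, this road is clearly shorter for ring B than steps 1–9. The chosen plan sets against it a bought aromatic ring, a highly reactive aryne that needs no dienophile activation, and simple commercial carbon sources (9 and 14).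

Alternative 2: Carboxylate-directed C–H annulation for ring A. The cut is the aryl–CH bond at C6 of ring A together with a temporary lactone C–O bond. 2,4-Bis(benzyloxy)benzoic acid A4 and the hexanoyl sulfoxonium ylide dimethylsulfoxonium 2-oxoheptylide A5 would react under [Cp*RhCl2]2 and AgSbF6 (trivalent rhodium) to give 6,8-bis(benzyloxy)-3-pentyl-1H-isochromen-1-one A6. In this step A5 acts as a carbene equivalent: the rhodacycle formed at the ortho C–H bond of A4 takes up the acyl carbene from A5, and the resulting ortho 2-oxoheptyl acid closes to the enol lactone A6. The merits are that A4 has only one ortho C–H bond, so there is no regiochemical question, that A5 should be available from 14 in one step by acylation of a sulfur ylide, and that A6 arrives in one step and opens to the keto acid with hydroxide. The weak points are that electron-rich ortho-alkoxybenzoic acids such as A4 are prone to protodecarboxylation under silver and rhodium salts at the temperatures such annulations need, and that A6 would still have to be opened, esterified, ketalized and saponified to reach 24, so the saving against steps 10–14 is small. Only ring A is addressed. In comparison, the same annulation applied to ring B would be shorter than the sequence to 16 here, and that is a real advantage. The chosen plan sets against it the absence of precious metals, a keto ester 22 that is ready for ketalization without lactone opening, and regiocontrol that comes from the polarization of the aryne and not from a directing group on an acid that can decarboxylate.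

Alternative 3: Polyketide aldol aromatization on the depside ester. The cut is the C1–C6 bond of ring A. The ring B aryl ester of a 3,5,7-trioxo acid with the distal ketone masked, benzyl 2-methoxy-6-[(2-pentyl-1,3-dioxolan-2-yl)methyl]-4-{[3,5,7-trioxo-8-(2-pentyl-1,3-dioxolan-2-yl)octanoyl]oxy}benzoate A7, would be treated with Cs2CO3 and then acid. Chain carbon C2 would add to the C7 ketone, giving the protected arthonioic acid A8 (benzyl ester, two dioxolanes, free ring A phenols). The merits are that the route is biomimetic, that ring A needs no phenol protection, and that the depside bond is made on an unhindered acyclic acyl donor, which avoids the crowded esterification of step 15. The weak points are serious. In A7 the aryl ester is the best leaving group in the molecule. Attack of the C5 enol oxygen on C1 gives a 4-hydroxypyranone, and Claisen attack of C6 on C1 gives an acylphloroglucinol. Both expel the ring B phenoxide and destroy the depside. Assembling A7 is itself a multistep task. In comparison, this is the shortest road on paper and the only one that makes the ester bond without steric strain. The chosen plan is longer, but each bond formation follows a precedented type and the depside ester is never placed next to an unprotected poly-β-carbonyl chain.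

Key step: step 4

Remark on the chemistry: the 2-(2-oxoalkyl)benzoic acids 16, 17 and 27 are written as open keto acids; their ring–chain (lactol) tautomers are the same compounds. Compounds 1, 9, 14 and 19 are taken as commercial.

## Steps

Step 1
Reactants: 1 5-bromovanillin (3-bromo-4-hydroxy-5-methoxybenzaldehyde)
Product: 3 2-bromo-6-methoxybenzene-1,4-diol, via aryl formate 2 (not isolated)
Conditions: H2O2 (30% aq.), NaOH, THF/H2O, 0 °C to rt, N2; then Na2S2O4, HCl
Reagents that add atoms: hydrogen peroxide, OO
Why: Dakin oxidation: hydroperoxide adds to the aldehyde para to the phenoxide, the electron-rich aryl group migrates to oxygen to give formate 2, and this is hydrolysed in the same flask; bromide and methyl ether are inert, and inert gas with dithionite should keep the hydroquinone from oxidizing to the quinone.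

Step 2
Reactants: 3 2-bromo-6-methoxybenzene-1,4-diol
Product: 7 4-hydroxy-2-methoxy-6-(trimethylsilyl)phenyl trifluoromethanesulfonate, via bis(trimethylsilyl) ether 4 (not isolated), via lithium phenoxide 5 (not isolated), via O-silyl triflate 6 (not isolated)
Conditions: (Me3Si)2NH, THF, 70 °C, evaporate; n-BuLi, THF, −100 to −78 °C; Tf2O, −100 to −78 °C; then 1 M HCl, THF, 0 °C
Reagents that add atoms: hexamethyldisilazane, C[Si](C)(C)N[Si](C)(C)C; trifluoromethanesulfonic anhydride, O=S(=O)(OS(=O)(=O)C(F)(F)F)C(F)(F)F
Why: Established one-pot route from ortho-bromophenols to ortho-silylaryl triflates: O-silylation, bromine–lithium exchange, retro-Brook 1,3 O-to-C silyl shift and triflation of phenoxide 5. Only the silyl ether ortho to the C–Li bond can migrate, so bromine fixes the regiochemistry; the remote O–SiMe3 group is a spectator and is hydrolysed in the acidic work-up.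

Step 3
Reactants: 7 4-hydroxy-2-methoxy-6-(trimethylsilyl)phenyl trifluoromethanesulfonate
Product: 8 4-(benzyloxy)-2-methoxy-6-(trimethylsilyl)phenyl trifluoromethanesulfonate
Conditions: BnBr, K2CO3, acetone, rt
Reagents that add atoms: benzyl bromide, BrCc1ccccc1
Why: Williamson etherification of the only free phenol; carbonate in acetone at room temperature without a crown ether should not attack the aryl–silicon bond, so the aryne is not released early.

Step 4
Reactants: 8 4-(benzyloxy)-2-methoxy-6-(trimethylsilyl)phenyl trifluoromethanesulfonate; 9 dimethyl malonate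
Product: 11 methyl 4-(benzyloxy)-2-methoxy-6-(2-methoxy-2-oxoethyl)benzoate, via aryne 10 (not isolated)
Conditions: CsF (3 equiv), 9 (1.5 equiv), MeCN, 80 °C
Reagents that add atoms: none
Why: Fluoride attacks silicon in 8 and triflate leaves from the neighbouring carbon to give aryne 10, while fluoride (or the aryl anion formed later) deprotonates 9. The malonate carbanion adds to the aryne carbon that carried silicon, remote from the methoxy group: the inductively withdrawing oxygen distorts the aryne so that the distal carbon is the more electrophilic one and the developing aryl anion sits beside OMe. This aryl anion closes onto an ester carbonyl (4-exo-trig) to a benzocyclobutenoxide, which fragments by C–C cleavage to the ester enolate; protonation should give 11 with CO2Me on C1 next to OMe and CH2CO2Me on C6. The closest known reaction type is the fluoride-induced acyl-alkylation of arynes, that is, aryne insertion into the C–C σ-bond of malonates and β-ketoesters. No ring is kept (the four-membered ring is transient) and no stereocenter is formed. The step needs regioselective addition, secured by the methoxy group beside the triple bond; the benzyloxy group para to the anionic carbon exerts only a weak opposing inductive pull. It also needs the ring closure to outrun protonation of the aryl anion, which anhydrous CsF in MeCN and the ester held in the ortho position should favour.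

Step 5
Reactants: 11 methyl 4-(benzyloxy)-2-methoxy-6-(2-methoxy-2-oxoethyl)benzoate
Product: 12 4-(benzyloxy)-2-(carboxymethyl)-6-methoxybenzoic acid
Conditions: KOH (excess), EtOH/H2O, reflux; then HCl
Reagents that add atoms: potassium hydroxide, [K+].[OH-]
Why: Saponification: the arylacetic ester is cleaved fast and the di-ortho-substituted benzoate on prolonged reflux, as is usual for 3,5-dialkoxyhomophthalates; the benzyl ether is stable to hydroxide.

Step 6
Reactants: 12 4-(benzyloxy)-2-(carboxymethyl)-6-methoxybenzoic acid
Product: 13 6-(benzyloxy)-8-methoxy-1H-isochromene-1,3(4H)-dione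
Conditions: Ac2O, toluene, 90 °C
Reagents that add atoms: none
Why: Cyclodehydration of a homophthalic acid to its six-membered anhydride, a standard reaction that needs no base and so should not acylate the benzylic carbon.

Step 7
Reactants: 13 6-(benzyloxy)-8-methoxy-1H-isochromene-1,3(4H)-dione; 14 hexanoyl chloride
Product: 16 4-(benzyloxy)-2-methoxy-6-(2-oxoheptyl)benzoic acid, via 4-hexanoyl anhydride 15 (not isolated)
Conditions: 1,1,3,3-tetramethylguanidine (TMG), Et3N, MeCN, −20 °C to rt; then 1 M NaOH, rt; then HCl to pH 1, 50 °C
Reagents that add atoms: water, O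
Why: C-acylation of the doubly activated C4 position of a homophthalic anhydride under amine and guanidine base gives enolized 15; hydrolytic ring opening then gives a β-keto acid that loses CO2 on acidification. This is the known homophthalic anhydride route to 2-(2-oxoalkyl)benzoic acids.

Step 8
Reactants: 16 4-(benzyloxy)-2-methoxy-6-(2-oxoheptyl)benzoic acid
Product: 17 4-hydroxy-2-methoxy-6-(2-oxoheptyl)benzoic acid
Conditions: H2 (1 atm), 10% Pd/C, EtOAc, rt
Reagents that add atoms: none
Why: Hydrogenolysis of an aryl benzyl ether; the aliphatic ketone and the carboxylic acid are inert under these conditions.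

Step 9
Reactants: 17 4-hydroxy-2-methoxy-6-(2-oxoheptyl)benzoic acid
Product: 18 benzyl 4-hydroxy-2-methoxy-6-(2-oxoheptyl)benzoate
Conditions: BnBr (1.05 equiv), KHCO3 (1.1 equiv), DMF, rt
Reagents that add atoms: benzyl bromide, BrCc1ccccc1
Why: Chemoselective carboxylate O-alkylation: bicarbonate deprotonates only the carboxylic acid (as its open keto carboxylate), so the phenol should stay free and the acidic benzylic CH2 untouched.

Step 10
Reactants: 19 methyl 2,4-dihydroxy-6-methylbenzoate (methyl orsellinate)
Product: 20 methyl 2,4-bis(benzyloxy)-6-methylbenzoate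
Conditions: BnBr (2.5 equiv), K2CO3, DMF, 60 °C
Reagents that add atoms: benzyl bromide, BrCc1ccccc1
Why: Double Williamson etherification; warm DMF and excess reagent are used because the 2-hydroxyl is hydrogen-bonded to the ester and reacts slowly.

Step 11
Reactants: 14 hexanoyl chloride
Product: 21 N-methoxy-N-methylhexanamide
Conditions: MeNH(OMe)·HCl, Et3N, CH2Cl2, 0 °C to rt
Reagents that add atoms: N,O-dimethylhydroxylamine hydrochloride, CNOC.Cl
Why: Acylation of the hydroxylamine by an acid chloride, the standard preparation of a Weinreb amide.

Step 12
Reactants: 20 methyl 2,4-bis(benzyloxy)-6-methylbenzoate; 21 N-methoxy-N-methylhexanamide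
Product: 22 methyl 2,4-bis(benzyloxy)-6-(2-oxoheptyl)benzoate
Conditions: lithium diisopropylamide (2.2 equiv), THF, −78 °C; then 21; aq. NH4Cl
Reagents that add atoms: none
Why: Lateral lithiation of an ortho-toluate followed by Weinreb ketone synthesis, as widely used for resorcylate side chains; the chelated tetrahedral adduct survives until the quench, which should prevent over-addition and lactonization, and the amide base is not strong enough to deprotonate the benzyl ethers at −78 °C.

Step 13
Reactants: 22 methyl 2,4-bis(benzyloxy)-6-(2-oxoheptyl)benzoate
Product: 23 methyl 2,4-bis(benzyloxy)-6-[(2-pentyl-1,3-dioxolan-2-yl)methyl]benzoate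
Conditions: Me3SiOCH2CH2OSiMe3, Me3SiOTf (cat.), CH2Cl2, −78 to −20 °C; pyridine quench
Reagents that add atoms: 1,2-bis(trimethylsilyloxy)ethane, C[Si](C)(C)OCCO[Si](C)(C)C
Why: Noyori ketalization under aprotic conditions at low temperature, chosen so that acid-catalysed enol lactonization of the keto ester to an isocoumarin is not given a chance.

Step 14
Reactants: 23 methyl 2,4-bis(benzyloxy)-6-[(2-pentyl-1,3-dioxolan-2-yl)methyl]benzoate
Product: 24 2,4-bis(benzyloxy)-6-[(2-pentyl-1,3-dioxolan-2-yl)methyl]benzoic acid
Conditions: KOH, DMSO/H2O, 100 °C; then aq. KHSO4 to pH 4, 0 °C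
Reagents that add atoms: potassium hydroxide, [K+].[OH-]
Why: Saponification of a di-ortho-substituted methyl benzoate with poorly solvated hydroxide in DMSO; dioxolane and benzyl ethers are stable to base, and the cold, weakly acidic work-up should keep the ketal.

Step 15
Reactants: 24 2,4-bis(benzyloxy)-6-[(2-pentyl-1,3-dioxolan-2-yl)methyl]benzoic acid; 18 benzyl 4-hydroxy-2-methoxy-6-(2-oxoheptyl)benzoate
Product: 25 benzyl 4-({2,4-bis(benzyloxy)-6-[(2-pentyl-1,3-dioxolan-2-yl)methyl]benzoyl}oxy)-2-methoxy-6-(2-oxoheptyl)benzoate
Conditions: DCC (1.2 equiv), DMAP (0.3 equiv), CH2Cl2, 0 °C to rt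
Reagents that add atoms: none
Why: Steglich esterification: the acylpyridinium ion formed from the O-acylisourea acylates the unhindered, fairly acidic phenol of 18; the non-acidic medium keeps the dioxolane, and DMAP is too weak a base to enolize the ring B ketone.

Step 16
Reactants: 25 benzyl 4-({2,4-bis(benzyloxy)-6-[(2-pentyl-1,3-dioxolan-2-yl)methyl]benzoyl}oxy)-2-methoxy-6-(2-oxoheptyl)benzoate
Product: 26 benzyl 4-{[2,4-bis(benzyloxy)-6-(2-oxoheptyl)benzoyl]oxy}-2-methoxy-6-(2-oxoheptyl)benzoate
Conditions: 1 M HCl/THF (1:3), rt
Reagents that add atoms: water, O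
Why: Acid-catalysed hydrolysis of a dialkyl ketone dioxolane through its oxocarbenium ion; benzyl ester, benzyl ethers and the hindered aryl ester should be stable to dilute aqueous acid at room temperature.

Step 17
Reactants: 26 benzyl 4-{[2,4-bis(benzyloxy)-6-(2-oxoheptyl)benzoyl]oxy}-2-methoxy-6-(2-oxoheptyl)benzoate
Product: 27 arthonioic acid
Conditions: H2 (1 atm), 10% Pd/C, EtOAc, rt
Reagents that add atoms: none
Why: Global hydrogenolysis of two aryl benzyl ethers and one benzyl ester under neutral conditions; the ketones and the depside ester are not reduced, and no base or acid is present that could trigger isocoumarin formation.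

## Compound list

1 | 5-bromovanillin (3-bromo-4-hydroxy-5-methoxybenzaldehyde) | COc1cc(C=O)cc(Br)c1O | starting material
2 | 3-bromo-4-hydroxy-5-methoxyphenyl formate | COc1cc(OC=O)cc(Br)c1O | intermediate (not isolated)
3 | 2-bromo-6-methoxybenzene-1,4-diol | COc1cc(O)cc(Br)c1O | intermediate
4 | 1-bromo-3-methoxy-2,5-bis(trimethylsilyloxy)benzene | COc1cc(O[Si](C)(C)C)cc(Br)c1O[Si](C)(C)C | intermediate (not isolated)
5 | lithium 2-methoxy-6-(trimethylsilyl)-4-(trimethylsilyloxy)phenoxide | [Li+].[O-]c1c(OC)cc(O[Si](C)(C)C)cc1[Si](C)(C)C | intermediate (not isolated)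
6 | 2-methoxy-6-(trimethylsilyl)-4-(trimethylsilyloxy)phenyl trifluoromethanesulfonate | COc1cc(O[Si](C)(C)C)cc([Si](C)(C)C)c1OS(=O)(=O)C(F)(F)F | intermediate (not isolated)
7 | 4-hydroxy-2-methoxy-6-(trimethylsilyl)phenyl trifluoromethanesulfonate | COc1cc(O)cc([Si](C)(C)C)c1OS(=O)(=O)C(F)(F)F | intermediate
8 | 4-(benzyloxy)-2-methoxy-6-(trimethylsilyl)phenyl trifluoromethanesulfonate | COc1cc(OCc2ccccc2)cc([Si](C)(C)C)c1OS(=O)(=O)C(F)(F)F | intermediate
9 | dimethyl malonate | COC(=O)CC(=O)OC | starting material
10 | 5-(benzyloxy)-3-methoxybenzyne (5-(benzyloxy)-3-methoxy-1,2-didehydrobenzene) | COC1=CC(OCc2ccccc2)=CC#C1 | intermediate (not isolated)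
11 | methyl 4-(benzyloxy)-2-methoxy-6-(2-methoxy-2-oxoethyl)benzoate | COC(=O)Cc1cc(OCc2ccccc2)cc(OC)c1C(=O)OC | intermediate
12 | 4-(benzyloxy)-2-(carboxymethyl)-6-methoxybenzoic acid | OC(=O)Cc1cc(OCc2ccccc2)cc(OC)c1C(=O)O | intermediate
13 | 6-(benzyloxy)-8-methoxy-1H-isochromene-1,3(4H)-dione | COc1cc(OCc2ccccc2)cc2c1C(=O)OC(=O)C2 | intermediate
14 | hexanoyl chloride | CCCCCC(=O)Cl | starting material
15 | 6-(benzyloxy)-4-hexanoyl-8-methoxy-1H-isochromene-1,3(4H)-dione | CCCCCC(=O)C1C(=O)OC(=O)c2c(OC)cc(OCc3ccccc3)cc21 | intermediate (not isolated)
16 | 4-(benzyloxy)-2-methoxy-6-(2-oxoheptyl)benzoic acid | CCCCCC(=O)Cc1cc(OCc2ccccc2)cc(OC)c1C(=O)O | intermediate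
17 | 4-hydroxy-2-methoxy-6-(2-oxoheptyl)benzoic acid | CCCCCC(=O)Cc1cc(O)cc(OC)c1C(=O)O | intermediate
18 | benzyl 4-hydroxy-2-methoxy-6-(2-oxoheptyl)benzoate | CCCCCC(=O)Cc1cc(O)cc(OC)c1C(=O)OCc1ccccc1 | intermediate
19 | methyl 2,4-dihydroxy-6-methylbenzoate (methyl orsellinate) | COC(=O)c1c(C)cc(O)cc1O | starting material
20 | methyl 2,4-bis(benzyloxy)-6-methylbenzoate | COC(=O)c1c(C)cc(OCc2ccccc2)cc1OCc1ccccc1 | intermediate
21 | N-methoxy-N-methylhexanamide | CCCCCC(=O)N(C)OC | intermediate
22 | methyl 2,4-bis(benzyloxy)-6-(2-oxoheptyl)benzoate | CCCCCC(=O)Cc1cc(OCc2ccccc2)cc(OCc2ccccc2)c1C(=O)OC | intermediate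
23 | methyl 2,4-bis(benzyloxy)-6-[(2-pentyl-1,3-dioxolan-2-yl)methyl]benzoate | CCCCCC1(Cc2cc(OCc3ccccc3)cc(OCc3ccccc3)c2C(=O)OC)OCCO1 | intermediate
24 | 2,4-bis(benzyloxy)-6-[(2-pentyl-1,3-dioxolan-2-yl)methyl]benzoic acid | CCCCCC1(Cc2cc(OCc3ccccc3)cc(OCc3ccccc3)c2C(=O)O)OCCO1 | intermediate
25 | benzyl 4-({2,4-bis(benzyloxy)-6-[(2-pentyl-1,3-dioxolan-2-yl)methyl]benzoyl}oxy)-2-methoxy-6-(2-oxoheptyl)benzoate | CCCCCC(=O)Cc1cc(OC(=O)c2c(CC3(CCCCC)OCCO3)cc(OCc3ccccc3)cc2OCc2ccccc2)cc(OC)c1C(=O)OCc1ccccc1 | intermediate
26 | benzyl 4-{[2,4-bis(benzyloxy)-6-(2-oxoheptyl)benzoyl]oxy}-2-methoxy-6-(2-oxoheptyl)benzoate | CCCCCC(=O)Cc1cc(OC(=O)c2c(CC(=O)CCCCC)cc(OCc3ccccc3)cc2OCc2ccccc2)cc(OC)c1C(=O)OCc1ccccc1 | intermediate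
27 | arthonioic acid, 4-{[2,4-dihydroxy-6-(2-oxoheptyl)benzoyl]oxy}-2-methoxy-6-(2-oxoheptyl)benzoic acid | CCCCCC(=O)Cc1cc(O)cc(O)c1C(=O)Oc1cc(CC(=O)CCCCC)c(C(=O)O)c(OC)c1 | target

## Step count and least certain steps

Total: 17 steps. Longest linear sequence: 12 steps (steps 1–9 and 15–17); the ring A branch (steps 10–14) joins at step 15.

**Step 4 (key step).** The most likely failure is protonation of the aryl anion before it closes onto the ester, which leads to plain α-arylation of the malonate without the ortho carboxyl group. A second arylation of malonate or product by further aryne is also possible; loss of regioselectivity is less likely. The fallback sets out from 19 and returns at 11. Selective benzylation of the non-chelated 4-hydroxyl (BnBr, K2CO3, acetone) would give methyl 4-(benzyloxy)-2-hydroxy-6-methylbenzoate F1. Methylation of the chelated hydroxyl (MeI, K2CO3, DMF) would give methyl 4-(benzyloxy)-2-methoxy-6-methylbenzoate F2. Lateral lithiation with lithium diisopropylamide (2 equiv) and C-carboxylation with dimethyl carbonate would then give 11, after which the route continues unchanged.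

**Step 2.** The most likely failure is loss of the differentiation between the two oxygens: silyl scrambling between phenoxide 5 and the remote silyl ether, or triflation at the remote oxygen, would lead to doubly triflated material. The fallback sets out from 3 and returns at 7. Silylation of the unhindered hydroxyl (t-BuMe2SiCl, imidazole, DMF, 0 °C) would give 2-bromo-4-[(tert-butyldimethylsilyl)oxy]-6-methoxyphenol F3. The same sequence of O-silylation, exchange, migration and triflation would pass through [2-bromo-4-[(tert-butyldimethylsilyl)oxy]-6-methoxyphenoxy]trimethylsilane F4 and lithium 4-[(tert-butyldimethylsilyl)oxy]-2-methoxy-6-(trimethylsilyl)phenoxide F5 to 4-[(tert-butyldimethylsilyl)oxy]-2-methoxy-6-(trimethylsilyl)phenyl trifluoromethanesulfonate F6. Its robust aryl silyl ether would then be cleaved with HCl in MeOH to give 7.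

**Step 7.** The most likely failures are O-acylation of the anhydride enolate in place of C-acylation, and hydroxide-induced retro-Claisen loss of the hexanoyl group during ring opening, which returns the homophthalic acid. The fallback sets out from 12 and returns at 16. Thermal condensation of 12 with neat 14 at about 200 °C (the classical acid-chloride route, in which anhydride formation, C-acylation and decarboxylation run in one flask) would give 6-(benzyloxy)-8-methoxy-3-pentyl-1H-isochromen-1-one F7. Opening the enol lactone with KOH in aqueous EtOH and acidifying would give 16.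

**Step 15.** The most likely failure is slow acyl transfer from the crowded O-acylisourea, so that rearrangement to the N-acylurea or attack of a dioxolane oxygen on the activated carboxyl takes over. The fallback sets out from 24 and returns at 25. Cyanuric fluoride and pyridine in CH2Cl2 would give the isolable 2,4-bis(benzyloxy)-6-[(2-pentyl-1,3-dioxolan-2-yl)methyl]benzoyl fluoride F8, a small and non-rearranging acyl donor. It would be combined with 18, i-Pr2NEt and DMAP to give 25.

**Step 16.** The most likely failure is cleavage of the depside linkage: once the ring A ketone (or its oxocarbenium precursor) is present under acid, an oxygen of that arm can add to the neighbouring aryl ester, close the lactone and expel the ring B phenol. The fallback avoids the acid step altogether; it sets out from 22 and returns at 27. Ketalization of 22 with 1,2-benzenedimethanol (as its bis(trimethylsilyl) ether with Me3SiOTf) would give methyl 2,4-bis(benzyloxy)-6-[(3-pentyl-1,5-dihydro-3H-2,4-benzodioxepin-3-yl)methyl]benzoate F9. Saponification as in step 14 would give 2,4-bis(benzyloxy)-6-[(3-pentyl-1,5-dihydro-3H-2,4-benzodioxepin-3-yl)methyl]benzoic acid F10. Steglich coupling with 18 would give benzyl 4-({2,4-bis(benzyloxy)-6-[(3-pentyl-1,5-dihydro-3H-2,4-benzodioxepin-3-yl)methyl]benzoyl}oxy)-2-methoxy-6-(2-oxoheptyl)benzoate F11. One hydrogenolysis over Pd/C would then remove the benzyl groups and the benzylic ketal together and give 27.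

## Further compounds

F1 | step 4 | methyl 4-(benzyloxy)-2-hydroxy-6-methylbenzoate | COC(=O)c1c(C)cc(OCc2ccccc2)cc1O
F2 | step 4 | methyl 4-(benzyloxy)-2-methoxy-6-methylbenzoate | COC(=O)c1c(C)cc(OCc2ccccc2)cc1OC
F3 | step 2 | 2-bromo-4-[(tert-butyldimethylsilyl)oxy]-6-methoxyphenol | COc1cc(O[Si](C)(C)C(C)(C)C)cc(Br)c1O
F4 | step 2 | [2-bromo-4-[(tert-butyldimethylsilyl)oxy]-6-methoxyphenoxy]trimethylsilane | COc1cc(O[Si](C)(C)C(C)(C)C)cc(Br)c1O[Si](C)(C)C
F5 | step 2 | lithium 4-[(tert-butyldimethylsilyl)oxy]-2-methoxy-6-(trimethylsilyl)phenoxide | [Li+].[O-]c1c(OC)cc(O[Si](C)(C)C(C)(C)C)cc1[Si](C)(C)C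
F6 | step 2 | 4-[(tert-butyldimethylsilyl)oxy]-2-methoxy-6-(trimethylsilyl)phenyl trifluoromethanesulfonate | COc1cc(O[Si](C)(C)C(C)(C)C)cc([Si](C)(C)C)c1OS(=O)(=O)C(F)(F)F
F7 | step 7 | 6-(benzyloxy)-8-methoxy-3-pentyl-1H-isochromen-1-one | CCCCCC1=Cc2cc(OCc3ccccc3)cc(OC)c2C(=O)O1
F8 | step 15 | 2,4-bis(benzyloxy)-6-[(2-pentyl-1,3-dioxolan-2-yl)methyl]benzoyl fluoride | CCCCCC1(Cc2cc(OCc3ccccc3)cc(OCc3ccccc3)c2C(=O)F)OCCO1
F9 | step 16 | methyl 2,4-bis(benzyloxy)-6-[(3-pentyl-1,5-dihydro-3H-2,4-benzodioxepin-3-yl)methyl]benzoate | CCCCCC1(Cc2cc(OCc3ccccc3)cc(OCc3ccccc3)c2C(=O)OC)OCc2ccccc2CO1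
F10 | step 16 | 2,4-bis(benzyloxy)-6-[(3-pentyl-1,5-dihydro-3H-2,4-benzodioxepin-3-yl)methyl]benzoic acid | CCCCCC1(Cc2cc(OCc3ccccc3)cc(OCc3ccccc3)c2C(=O)O)OCc2ccccc2CO1
F11 | step 16 | benzyl 4-({2,4-bis(benzyloxy)-6-[(3-pentyl-1,5-dihydro-3H-2,4-benzodioxepin-3-yl)methyl]benzoyl}oxy)-2-methoxy-6-(2-oxoheptyl)benzoate | CCCCCC(=O)Cc1cc(OC(=O)c2c(CC3(CCCCC)OCc4ccccc4CO3)cc(OCc3ccccc3)cc2OCc2ccccc2)cc(OC)c1C(=O)OCc1ccccc1
A1 | alternative 1 | 1,1-dimethoxy-3-(trimethylsilyloxy)buta-1,3-diene | COC(OC)=CC(=C)O[Si](C)(C)C
A2 | alternative 1 | benzyl 4-(2-pentyl-1,3-dioxolan-2-yl)but-2-ynoate | CCCCCC1(CC#CC(=O)OCc2ccccc2)OCCO1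
A3 | alternative 1 | benzyl 4-hydroxy-2-methoxy-6-[(2-pentyl-1,3-dioxolan-2-yl)methyl]benzoate | CCCCCC1(Cc2cc(O)cc(OC)c2C(=O)OCc2ccccc2)OCCO1
A4 | alternative 2 | 2,4-bis(benzyloxy)benzoic acid | OC(=O)c1ccc(OCc2ccccc2)cc1OCc1ccccc1
A5 | alternative 2 | dimethylsulfoxonium 2-oxoheptylide (1-[dimethyl(oxo)-lambda6-sulfanylidene]heptan-2-one) | CCCCCC(=O)C=S(C)(C)=O
A6 | alternative 2 | 6,8-bis(benzyloxy)-3-pentyl-1H-isochromen-1-one | CCCCCC1=Cc2cc(OCc3ccccc3)cc(OCc3ccccc3)c2C(=O)O1
A7 | alternative 3 | benzyl 2-methoxy-6-[(2-pentyl-1,3-dioxolan-2-yl)methyl]-4-{[3,5,7-trioxo-8-(2-pentyl-1,3-dioxolan-2-yl)octanoyl]oxy}benzoate | CCCCCC1(CC(=O)CC(=O)CC(=O)CC(=O)Oc2cc(CC3(CCCCC)OCCO3)c(C(=O)OCc3ccccc3)c(OC)c2)OCCO1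
A8 | alternative 3 | benzyl 4-({2,4-dihydroxy-6-[(2-pentyl-1,3-dioxolan-2-yl)methyl]benzoyl}oxy)-2-methoxy-6-[(2-pentyl-1,3-dioxolan-2-yl)methyl]benzoate | CCCCCC1(Cc2cc(O)cc(O)c2C(=O)Oc2cc(CC3(CCCCC)OCCO3)c(C(=O)OCc3ccccc3)c(OC)c2)OCCO1
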